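**Assumptions:** The target SMILES has no stereocentres, so "single enantiomer" holds trivially. The stereocentres in the dione intermediate (9) are destroyed on aromatisation. I assume olivetolic acid, dimethyl (1-diazo-2-oxopropyl)phosphonate, hexanal and dibenzyl malonate are commercial.

## Retrosynthetic overview
1. Target ⇐ global hydrogenolysis (ring-A OBn, ring-B CO2Bn) ⇐ chemoselective O-methylation of the ring-B resorcylate, which also methylates the freed ring-A acid.
2. The diaryl ether is not made by Ullmann, SNAr or Chan–Lam coupling. The Ar–O bond is made at the enone stage, and the pentasubstituted ring B is built last around it. Ring B comes from a Michael/Claisen [3+3] annulation of an α-aryloxy enone with dibenzyl malonate, then dehydrogenative aromatisation. This fixes the oxygen at ring-B C1 by construction.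
3. The α-aryloxy enone comes from Rh-carbenoid O–H insertion of the ring-A phenol into the Ohira–Bestmann diazo phosphonate, then HWE with hexanal.
4. Ring A comes from commercial olivetolic acid, with a tert-butyl ester (to block benzofuranone Dieckmann closure) and a selective 4-O-benzyl group.
5. Ring order: ring A (commercial) first, ring B last.

## Route

**Step 1**
Reactants: 1, olivetolic acid (2,4-dihydroxy-6-pentylbenzoic acid)
Product: 2, tert-butyl 2,4-dihydroxy-6-pentylbenzoate
Conditions: tBuOC(=NH)CCl3 (2.5 equiv), BF3·OEt2 (5 mol%), CH2Cl2/cyclohexane, rt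
Reagents that add atoms: tert-butyl 2,2,2-trichloroacetimidate, CC(C)(C)OC(=N)C(Cl)(Cl)Cl
Why: Acid-catalysed imidate tert-butylation (Armstrong-type) esterifies the carboxylic acid selectively over the phenols, without heat that would decarboxylate the acid. The tert-butyl ester is too hindered to be attacked by enolates in Step 5.

**Step 2**
Reactants: 2
Product: 3, tert-butyl 4-(benzyloxy)-2-hydroxy-6-pentylbenzoate
Conditions: BnBr (1.05 equiv), K2CO3, KI (cat.), acetone, reflux
Reagents that add atoms: benzyl bromide, BrCc1ccccc1
Why: Regioselective phenol alkylation. The 4-OH is the more acidic, non-chelated phenol; the 2-OH is locked in an H-bond to the ester carbonyl and stays free for Step 3.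

**Step 3**
Reactants: 3; 4, dimethyl (1-diazo-2-oxopropyl)phosphonate (Ohira–Bestmann reagent, COP(=O)(OC)C(=[N+]=[N-])C(C)=O)
Product: 5, dimethyl {1-[5-(benzyloxy)-2-(tert-butoxycarbonyl)-3-pentylphenoxy]-2-oxopropyl}phosphonate
Conditions: Rh2(OAc)4 (1 mol%), 1,2-DCE, 60 °C, slow addition of 4
Reagents that add atoms: none (4 is the numbered reactant)
Why: Rh(II)-carbenoid O–H insertion of a phenol (as for α-diazo-β-ketoesters). This forms the Ar–O–C bond on an sp3 carbon, so no aryl C–O coupling is needed.

**Step 4**
Reactants: 5; 6, hexanal (CCCCCC=O)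
Product: 7, 3-[5-(benzyloxy)-2-(tert-butoxycarbonyl)-3-pentylphenoxy]non-3-en-2-one (E/Z mixture)
Conditions: LiCl, DBU, MeCN, 0 °C → rt
Reagents that add atoms: none (6 is the numbered reactant)
Why: Masamune–Roush Horner–Wadsworth–Emmons olefination places the C=C regiospecifically next to the aryloxy carbon, which avoids the regiochemical ambiguity of a direct aldol of aryloxyacetone. The alkene geometry is irrelevant because it is consumed in Step 5.

**Step 5**
Reactants: 7; 8, dibenzyl malonate (O=C(CC(=O)OCc1ccccc1)OCc1ccccc1)
Product: 9, benzyl 5-aryloxy-2,4-dioxo-6-pentylcyclohexane-1-carboxylate (Ar = 5-benzyloxy-2-tert-butoxycarbonyl-3-pentylphenyl; mixture of diastereomers and tautomers)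
Conditions: NaH (2.5 equiv), THF, 0 → 65 °C; then aq. NH4Cl/HCl
Reagents that add atoms: none (8 is the numbered reactant; BnOH is lost)
Why: Michael addition of the malonate at the β-pentyl carbon, then intramolecular Claisen (Dieckmann-type) closure of the enone CH3 enolate onto the second malonate ester. Ring B is thus assembled with O at C1, pentyl at C6 and CO2Bn at C5. Proposed new method: α-aryloxy-enone variant of the Michael/Claisen cyclohexane-1,3-dione synthesis; the closest known reaction is dimethyl malonate + 3-nonen-2-one → 2-carbomethoxy-5-pentylcyclohexane-1,3-dione (the olivetol route). Here the α-OAr adds steric bulk, but the enone stays a good acceptor. The tert-butyl ring-A ester suppresses Dieckmann closure of the α-aryloxy enolate into a benzofuranone.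

**Step 6**
Reactants: 9
Product: 10, benzyl 2,4-dihydroxy-5-aryloxy-6-pentylbenzoate (Ar as above)
Conditions: DDQ (1.2 equiv), 1,4-dioxane, 80 °C
Reagents that add atoms: none
Why: Dehydrogenative aromatisation. DDQ abstracts hydride from the γ-C–H of the β-ketoester/vinylogous-acid enol, loses a proton, and the dienone tautomerises to the resorcylate. This oxidation level is the only one that yields the arene, and it destroys all ring stereocentres. Conditions are neutral, so the tert-butyl ester and both benzyl groups survive.

**Step 7**
Reactants: 10
Product: 11, ring-A free acid (ring-B benzyl ester retained)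
Conditions: TFA/CH2Cl2 (1:4), Et3SiH (3 equiv), 0 °C → rt
Reagents that add atoms: none
Why: Acidolysis of the tert-butyl ester. The silane scavenges the tert-butyl cation so the electron-rich arenes are not alkylated. The benzyl ether and benzyl ester are stable to these conditions.

**Step 8**
Reactants: 11
Product: 12, methyl ester on ring A and 2-OMe on ring B (ring-B C4-OH still free)
Conditions: MeI (3 equiv), KHCO3 (3 equiv), DMF, rt
Reagents that add atoms: methyl iodide, CI
Why: The carboxylate methylates fastest. The ring-B C2-OH, para to the ester, is the more acidic phenol and is alkylated under the mild base. The C4-OH is H-bonded to the ester carbonyl and is untouched.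

**Step 9**
Reactants: 12
Product: 13, Epiphorellic acid 1
Conditions: H2 (1 atm), 10% Pd/C, EtOAc, rt
Reagents that add atoms: hydrogen, [H][H]
Why: Hydrogenolysis removes the ring-A benzyl ether and the ring-B benzyl ester together. The methyl ester, diaryl ether, methoxy group and free phenols are retained.

## Compound list
1 | olivetolic acid | CCCCCc1cc(O)cc(O)c1C(=O)O | starting material
2 | tert-butyl 2,4-dihydroxy-6-pentylbenzoate | CCCCCc1cc(O)cc(O)c1C(=O)OC(C)(C)C | intermediate
3 | tert-butyl 4-(benzyloxy)-2-hydroxy-6-pentylbenzoate | CCCCCc1cc(OCc2ccccc2)cc(O)c1C(=O)OC(C)(C)C | intermediate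
4 | dimethyl (1-diazo-2-oxopropyl)phosphonate | COP(=O)(OC)C(=[N+]=[N-])C(C)=O | starting material
5 | aryloxy β-ketophosphonate | COP(=O)(OC)C(Oc1cc(OCc2ccccc2)cc(CCCCC)c1C(=O)OC(C)(C)C)C(C)=O | intermediate
6 | hexanal | CCCCCC=O | starting material
7 | α-aryloxy enone (E/Z) | CCCCCC=C(Oc1cc(OCc2ccccc2)cc(CCCCC)c1C(=O)OC(C)(C)C)C(C)=O | intermediate
8 | dibenzyl malonate | O=C(CC(=O)OCc1ccccc1)OCc1ccccc1 | starting material
9 | cyclohexane-1,3-dione ester | O=C1CC(=O)C(Oc2cc(OCc3ccccc3)cc(CCCCC)c2C(=O)OC(C)(C)C)C(CCCCC)C1C(=O)OCc1ccccc1 | intermediate
10 | ring-B resorcylate diaryl ether | CCCCCc1cc(OCc2ccccc2)cc(Oc2c(O)cc(O)c(C(=O)OCc3ccccc3)c2CCCCC)c1C(=O)OC(C)(C)C | intermediate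
11 | ring-A free acid | CCCCCc1cc(OCc2ccccc2)cc(Oc2c(O)cc(O)c(C(=O)OCc3ccccc3)c2CCCCC)c1C(=O)O | intermediate
12 | methylated, fully protected diaryl ether | CCCCCc1cc(OCc2ccccc2)cc(Oc2c(OC)cc(O)c(C(=O)OCc3ccccc3)c2CCCCC)c1C(=O)OC | intermediate
13 | Epiphorellic acid 1 | CCCCCc1cc(O)cc(Oc2c(OC)cc(O)c(C(=O)O)c2CCCCC)c1C(=O)OC | target

Simple reagents (TBTA, BnBr, MeI, H2) are given with SMILES in the step lines and are not numbered.

## Step count
- Total steps: 9.
- Longest linear sequence: 9 steps (1 → 2 → 3 → 5 → 7 → 9 → 10 → 11 → 12 → 13, with 4, 6 and 8 as convergent inputs).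

## Three steps most likely to fail
1. **Step 5, Michael/Claisen annulation.** The α-aryloxy enone is a hindered trisubstituted acceptor, and enolate side reactions (benzofuranone closure, retro-Michael) compete.
   Fallback: reverse the polarity. Make the aryloxyacetate ArOCH2CO2Me from 3 and methyl bromoacetate. Add its silyl ketene acetal, under Lewis-acid Mukaiyama–Michael conditions, to benzyl 2-acetyloct-2-enoate (benzyl acetoacetate + hexanal). Then close the ring by Weiler-dianion Dieckmann (LDA) to reach the same dione 9.
2. **Step 6, dehydrogenative aromatisation.** DDQ may over-oxidise the electron-rich resorcylate, or the dione may be only partly converted.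
   Fallback: a different mechanism, α-bromination then E2 (pyridinium tribromide, then Li2CO3/LiBr, DMF, 80 °C). A second option is Pd(II)/O2 (Stahl-type) aerobic dehydrogenation.
3. **Step 3, Rh-carbenoid O–H insertion** into the chelated, ortho-ester-hindered phenol, which may give low yield or diazo dimerisation.
   Fallback: alkylate 3 with chloroacetone (K2CO3, KI), form the aryloxy-carbon enolate (LDA, −78 °C) and add hexanal. Then dehydrate the aldol (MsCl, Et3N, then DBU) to reach enone 7 without any carbenoid.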